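Decide to run the flask to the end of the time allowed: no listed step takes monomer out of chains, so the open question is how much stands in chains by then.

| flask | free monomer | pre-initiator | remark | time |
|---|---|---|---|---|
| beta | 10 mM (fed, over 40 s) | 0.65 mM | run made earlier |  |
| theta | 10 mM (fed, over 40 s) | 1.5 mM | run made earlier |  |
| flask | 10 mM (fed, over 40 s) | 0.97 mM |  | 25 min |

| run | time / min | monomer in chains / % | free monomer / % |
|---|---|---|---|
| beta | 6.00 | 5.6 | 95.0 |
| beta | 8.00 | 10.2 | 89.2 |
| beta | 10.0 | 17.7 | 81.4 |
| beta | 12.0 | 26.7 | 72.4 |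
| beta | 15.0 | 42.8 | 57.2 |
| theta | 6.00 | 10.7 | 88.6 |
| theta | 8.00 | 21.8 | 78.0 |
| theta | 10.0 | 35.6 | 64.4 |
| theta | 12.0 | 50.1 | 49.8 |
| theta | 15.0 | 69.5 | 30.4 |

(standard deviation of a reading: 0.5 percentage points)

1. when, up to 25 min, the flask holds most monomer in chains
2. the amount of monomer in chains, in percent of the free monomer charged, at that time

1. Follow one free monomer molecule. Each minute it has a chance of joining a chain, and that chance is the drop of ln[free monomer] per minute, a pseudo-first-order constant. Between 12.0 min and 15.0 min it reads 0.0786 min⁻¹ in beta and 0.165 min⁻¹ in theta.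
2. Divide each by its pre-initiator charge: 0.121 min⁻¹ mM⁻¹ and 0.110 min⁻¹ mM⁻¹. Their mean, 0.115 min⁻¹ mM⁻¹, is the capture chance per mM of pre-initiator, read at about 13.5 min.
3. Scaled to the flask, the estimated capture chance is 0.112 min⁻¹ at that time, and the estimated drop of ln[free monomer] is 0.802 at 15.0 min.
4. Low extreme: the flask's capture chance stays at 0.112 min⁻¹ from 15.0 min on. Chains reach 85.3%.
5. High extreme: it keeps growing in proportion to time, to 0.207 min⁻¹ at 25 min. Chains reach 91.4%.
6. No listed step removes living ends, so the chance shouldn't fall. New living ends use free monomer, so the growth of the chance should slacken as free monomer falls. My own reckoning takes the middle, 88.4%.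

The forecast says 25 min (range 24.5 min to 25 min) and 91% (range 85% to 95%), above my middle, holding that “the rate scales roughly with pre-initiator”.

The flask gives 90.5% at 25.0 min.

    free monomer + initiator → living end + monomer in chains (k = 6.70 M⁻¹ min⁻¹)
    free monomer + living end → monomer in chains + living end, rate k2*[living end]*[free monomer] (k = 1100 M⁻¹ min⁻¹)
    initiator ⇌ dormant form (K = 0.410, k = 0.630 min⁻¹)
    pre-initiator → initiator (k = 0.0430 min⁻¹)

The time limit stops the flask while it is still climbing: the same flask run to 250 min reaches 100% against 90.5%. At 25.0 min the flask's 0.158 mM of living end gives a capture chance of 0.173 min⁻¹, above the low extreme's 0.112 min⁻¹ and below the high extreme's 0.207 min⁻¹. The neighbour flask with 4.0 mM of free monomer ends at a capture chance of 0.109 min⁻¹, about the 0.112 min⁻¹ estimated for the flask at 13.5 min, and holds 72.8% in chains.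

The numbers in the tables stem from a simulated flask with made-up constants.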